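**Retrosynthetic overview**
1. Target 9 ⇒ dichloride 7: both aryl C–O bonds are made last, by a twofold C–Cl → C–OMe coupling with NaOMe at copper (the key step).
2. 7 ⇒ alkylborane 6 + 1-bromo-3,5-dichlorobenzene 5: aryl–alkyl bond by B-alkyl Suzuki–Miyaura coupling at C–Br only; 6 ⇒ alkene 3 + 9-BBN 4.
3. 3 ⇒ Grignard reagent 1 + 8-bromooct-1-ene 2: sp3–sp3 bond by copper-catalysed alkylation.
4. No ring is formed; both benzene rings are bought intact.

Assumption: the target has no stereocentre (it is achiral), so no stereocontrol is needed and the route gives the one compound drawn.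

Ligand L for step 3 (catalyst component, 10 mol%): N1,N2-bis(2,6-diisopropylphenyl)benzene-1,2-diamine, CC(C)c1cccc(C(C)C)c1Nc1ccccc1Nc1c(C(C)C)cccc1C(C)C. It is made in one palladium-catalysed amination from 1,2-dibromobenzene and 2,6-diisopropylaniline.

**Route**

Step 1
Reactants: 1 (2-phenylethyl)magnesium chloride (1.0 M in THF, 1.3 equiv); 2 8-bromooct-1-ene
Product: 3 dec-9-en-1-ylbenzene
Conditions: Li2CuCl4 (3 mol%), NMP (4 equiv), THF, 0 °C to rt, 3 h; aq NH4Cl
Reagents that add atoms: none
Why: Kochi-type copper-catalysed sp3–sp3 Grignard cross-coupling, in which the catalytic alkylcuprate from 1 displaces the unhindered primary bromide of 2 while the remote terminal alkene stays untouched.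

Step 2
Reactants: 3 dec-9-en-1-ylbenzene (1.15 equiv); 4 9-borabicyclo[3.3.1]nonane (9-BBN, 0.5 M in THF, 1.2 equiv); 5 1-bromo-3,5-dichlorobenzene (1.0 equiv)
Product: 7 1,3-dichloro-5-(10-phenyldecyl)benzene, via B-(10-phenyldecyl)-9-BBN 6 (not isolated)
Conditions: 4, THF, 0 °C to rt, 4 h; then 5, Pd(dppf)Cl2·CH2Cl2 (3 mol%), 3 M aq NaOH (3 equiv), THF, 60 °C, 12 h
Reagents that add atoms: none
Why: 9-BBN hydroborates the terminal alkene anti-Markovnikov, and the hydroxyborate of 6 then undergoes B-alkyl Suzuki–Miyaura coupling in which dppf-ligated zerovalent palladium inserts into C–Br far faster than into C–Cl, so both chlorides are kept.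

Step 3
Reactants: 7 1,3-dichloro-5-(10-phenyldecyl)benzene
Product: 9 1,3-dimethoxy-5-(10-phenyldecyl)benzene, via 1-chloro-3-methoxy-5-(10-phenyldecyl)benzene 8 (not isolated)
Conditions: CuI (5 mol%), L (10 mol%), NaOMe (3.0 equiv), DMSO, 55 °C, 24 h, N2
Reagents that add atoms: sodium methoxide, C[O-].[Na+]
Why: Proposed new method: a twofold Ullmann-type C(aryl)–O coupling of an unactivated aryl dichloride with methoxide at one copper catalyst, in which NaOMe deprotonates L to a chelating diamide that gives a bent, anionic, electron-rich cuprate of monovalent copper able to add oxidatively into an aryl C–Cl bond at 55 °C (the step that limits ordinary Ullmann methoxylation to aryl bromides and iodides), the resulting trivalent copper aryl methoxide forms the C–O bond by reductive elimination without the beta-hydride elimination that causes hydrodehalogenation at palladium methoxides, the 2,6-diisopropyl groups block N-arylation of the ligand, and the first methoxy group in 8 is meta to the remaining chloride so it does not slow the second coupling; the closest known reaction types are copper/anionic N1,N2-diarylbenzene-1,2-diamine etherification of aryl bromides with aliphatic alcohols, amination of aryl chlorides with that ligand class, and classical CuBr/NaOMe methoxylation of aryl bromides.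

**Compound list**
1 | (2-phenylethyl)magnesium chloride | Cl[Mg]CCc1ccccc1 | starting material
2 | 8-bromooct-1-ene | C=CCCCCCCBr | starting material
3 | dec-9-en-1-ylbenzene (10-phenyldec-1-ene) | C=CCCCCCCCCc1ccccc1 | intermediate
4 | 9-borabicyclo[3.3.1]nonane (9-BBN) | B1C2CCCC1CCC2 | starting material
5 | 1-bromo-3,5-dichlorobenzene | Clc1cc(Cl)cc(Br)c1 | starting material
6 | 9-(10-phenyldecyl)-9-borabicyclo[3.3.1]nonane (B-(10-phenyldecyl)-9-BBN) | c1ccccc1CCCCCCCCCCB1C2CCCC1CCC2 | intermediate
7 | 1,3-dichloro-5-(10-phenyldecyl)benzene | Clc1cc(Cl)cc(CCCCCCCCCCc2ccccc2)c1 | intermediate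
8 | 1-chloro-3-methoxy-5-(10-phenyldecyl)benzene | COc1cc(Cl)cc(CCCCCCCCCCc2ccccc2)c1 | intermediate
9 | 1,3-dimethoxy-5-(10-phenyldecyl)benzene | COc1cc(CCCCCCCCCCc2ccccc2)cc(OC)c1 | target

**Step count and risks**
Total steps: 3. Longest linear sequence: 3 (1 + 2 → 3 → 7 → 9).

Most likely to fail, in order:

Step 3 (the proposed new copper-catalysed twofold methoxylation). The risks are slow oxidative addition into C–Cl, stalling at mono-ether 8, catalyst loss, and base-induced aryne formation above about 80 °C that would give regioisomers. The fallback uses known chemistry, sets out from 7 and comes back at 9. Palladium-catalysed twofold hydroxylation of 7 (Pd2(dba)3 2 mol%, tBuXPhos 8 mol%, KOH 6 equiv, 1,4-dioxane/H2O 1:1, 100 °C, then HCl) gives 5-(10-phenyldecyl)benzene-1,3-diol F1. Williamson methylation of F1 (MeI 3 equiv, K2CO3 4 equiv, acetone, 56 °C) gives 9. The ring C–O bonds are then made with hydroxide at palladium and the O–CH3 bonds by alkylation.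

Step 2 (B-alkyl Suzuki coupling). The risks are partial insertion into C–Cl, and beta-hydride elimination or protodeboronation of 6. The fallback sets out from 3 and 5 and comes back at 7, without borane or palladium. Radical anti-Markovnikov addition of HBr to 3 (HBr gas, hexane, cat. dibenzoyl peroxide, 0 °C) gives (10-bromodecyl)benzene F2. Magnesium turnings with LiCl in THF insert into the C–Br bond of 5 only and give (3,5-dichlorophenyl)magnesium bromide F3. Iron-catalysed aryl Grignard–alkyl bromide coupling of F3 with F2 (FeCl3 5 mol%, TMEDA 1.2 equiv, THF, 0 °C, slow addition of F3) gives 7.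

Step 1 (copper-catalysed sp3–sp3 coupling). The risks are homocoupling to 1,4-diphenylbutane and elimination of 2. The fallback sets out from 4 and comes back at 3. 9-BBN 4 is added to deca-1,9-diene (3 equiv, THF, 0 °C to rt; the excess diene is distilled back) to give 9-(dec-9-en-1-yl)-9-borabicyclo[3.3.1]nonane F4. Coupling of F4 with bromobenzene (Pd(dppf)Cl2·CH2Cl2 3 mol%, 3 M aq NaOH, THF, 60 °C) gives 3.

**Further compounds**
F1 | step 3 | 5-(10-phenyldecyl)benzene-1,3-diol | Oc1cc(O)cc(CCCCCCCCCCc2ccccc2)c1
F2 | step 2 | (10-bromodecyl)benzene | BrCCCCCCCCCCc1ccccc1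
F3 | step 2 | (3,5-dichlorophenyl)magnesium bromide | Clc1cc(Cl)cc([Mg]Br)c1
F4 | step 1 | 9-(dec-9-en-1-yl)-9-borabicyclo[3.3.1]nonane | C=CCCCCCCCCB1C2CCCC1CCC2
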